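**Retrosynthetic overview**
1. Target 9 ⇐ tertiary vinyl carbinol 8: allylic 1,3‑transposition with bromide installs C8–Br and the exocyclic Z‑alkene in one step.
2. 8 ⇐ α‑acetoxy ketone 7 (vinyl addition to C6=O) ⇐ dibromo ketone 6 (acetate displaces the α‑bromide; C1 set thermodynamically).
3. Key disconnection C1–C2: 6 ⇐ acyclic α,α‑dibromomethyl ketone 5 by 6‑endo bromine‑atom‑transfer radical cyclisation. The ketone α‑carbon reacts with reversed (enolonium‑type) polarity with the unactivated vinyl group, and the neopentyl C3–Br forms in the same step.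
4. 5 ⇐ (S)‑α‑chloro aldehyde 3 + LiCHBr2, then oxidation; 3 ⇐ 3,3‑dimethylpent‑4‑enal 2 by organocatalytic α‑chlorination (sole source of absolute configuration) ⇐ methyl 3,3‑dimethylpent‑4‑enoate 1.
5. Ring order: the single cyclohexane ring is formed in step 5; no other ring is made.

Atom labels used in the explanations are those of the target: C1 = CH–OAc, C2 = ring CH2, C3 = CHBr, C4 = CMe2, C5 = CHCl, C6 = ring alkene carbon, C7 = exocyclic =CH, C8 = CH2Br.

Assumption: the (5S)-imidazolidinone catalyst in step 2 is taken to give the 2S chloro aldehyde; if the opposite sense is found, its mirror image is used with no other change.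

**Step 1**
Reactants: 1 methyl 3,3-dimethylpent-4-enoate
Product: 2 3,3-dimethylpent-4-enal
Conditions: iBu2AlH (1.05 equiv), CH2Cl2, −78 °C; aq work-up
Reagents that add atoms: none
Why: Ester-to-aldehyde partial reduction, in which the tetrahedral aluminium hemiacetal survives at −78 °C until hydrolysis so that reduction stops at the aldehyde; no stereocentre is involved.

**Step 2**
Reactants: 2 3,3-dimethylpent-4-enal
Product: 3 (2S)-2-chloro-3,3-dimethylpent-4-enal
Conditions: (5S)-5-benzyl-2,2,3-trimethylimidazolidin-4-one·CF3CO2H (5 mol%), 2,3,4,5,6,6-hexachlorocyclohexa-2,4-dien-1-one (1.2 equiv), acetone, −30 °C; filtered through silica, solvent-exchanged and used at once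
Reagents that add atoms: 2,3,4,5,6,6-hexachlorocyclohexa-2,4-dien-1-one, O=C1C(Cl)=C(Cl)C(Cl)=C(Cl)C1(Cl)Cl
Why: Enamine-mediated organocatalytic α-chlorination of an aldehyde, in which the benzyl group of the chiral imidazolidinone shields one face of the E-enamine so that electrophilic chlorine sets the 2S centre (C5 of the target), β-quaternary aldehydes being expected to be tolerated by this reaction.

**Step 3**
Reactants: 3 (2S)-2-chloro-3,3-dimethylpent-4-enal
Product: 4 (3S)-1,1-dibromo-3-chloro-4,4-dimethylhex-5-en-2-ol (both C2 epimers)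
Conditions: CH2Br2 (1.5 equiv), LiN(iPr)2 (1.4 equiv), THF, −78 °C; then 3; AcOH quench at −78 °C
Reagents that add atoms: dibromomethane, BrCBr
Why: 1,2-Addition of the carbenoid LiCHBr2 to the aldehyde brings in C1 at the right oxidation level, the cold acidic quench preventing closure to a bromo epoxide and protecting the α-chloro centre, and the new carbinol centre is irrelevant because it is oxidised next.

**Step 4**
Reactants: 4 (3S)-1,1-dibromo-3-chloro-4,4-dimethylhex-5-en-2-ol
Product: 5 (3S)-1,1-dibromo-3-chloro-4,4-dimethylhex-5-en-2-one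
Conditions: Dess–Martin periodinane (1.3 equiv), CH2Cl2, 0 °C to rt
Reagents that add atoms: none
Why: Dess–Martin oxidation of the secondary alcohol under non-basic conditions gives the α,α-dibromomethyl ketone without enolising the α′-chloro stereocentre.

**Step 5**
Reactants: 5 (3S)-1,1-dibromo-3-chloro-4,4-dimethylhex-5-en-2-one
Product: 6 (2S,4R)-4,6-dibromo-2-chloro-3,3-dimethylcyclohexan-1-one (both C6 epimers, the α-bromo ketone carbon)
Conditions: CuBr (5 mol%), tris(2-pyridylmethyl)amine (5 mol%), AIBN (10 mol%), degassed 1,2-dichloroethane (0.02 M), 60 °C; minor epimer at target C3 removed by chromatography before any further step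
Reagents that add atoms: none
Why: Kharasch-type bromine-atom-transfer radical cyclisation, in which the copper catalyst abstracts one bromine to give an α-keto radical at C1 (a ketone α-carbon reacting with reversed, electrophilic enolonium-like polarity) that adds to the terminal alkene carbon C2 in the 6-endo mode expected for radicals with the carbonyl inside the forming ring (5-exo attack at C3 is further blocked by the quaternary C4), and the C3 radical then takes bromine from the divalent copper bromide complex on the face anti to the axial α-chlorine, which places the neopentyl C3–Br equatorial and trans to Cl.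

**Step 6**
Reactants: 6 (2S,4R)-4,6-dibromo-2-chloro-3,3-dimethylcyclohexan-1-one
Product: 7 (1S,3S,5R)-5-bromo-3-chloro-4,4-dimethyl-2-oxocyclohexyl acetate
Conditions: KOAc (3 equiv), AcOH (1 equiv), 18-crown-6 (10 mol%), MeCN, 40 °C
Reagents that add atoms: potassium acetate, CC(=O)[O-].[K+]
Why: SN2 displacement of the carbonyl-activated α-bromide by acetate (the neopentyl C–Br and C–Cl bonds are inert), followed by enol-mediated equilibration under the buffered conditions to the equatorial acetate, cis to the equatorial bromine and trans to the axial chlorine, which sets C1 (S) under thermodynamic control.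

**Step 7**
Reactants: 7 (1S,3S,5R)-5-bromo-3-chloro-4,4-dimethyl-2-oxocyclohexyl acetate
Product: 8 (1S,3S,5R)-5-bromo-3-chloro-2-ethenyl-2-hydroxy-4,4-dimethylcyclohexyl acetate (both C2 epimers)
Conditions: CH2=CHMgBr (1.5 equiv), CeCl3 (1.6 equiv), THF, −78 °C; AcOH quench at −78 °C
Reagents that add atoms: vinylmagnesium bromide, C=C[Mg]Br
Why: 1,2-Addition of a weakly basic organocerium reagent (Imamoto conditions) to the hindered, enolisable ketone is much faster than attack on the acetate at −78 °C and the cold acidic quench suppresses 1,2-acyl migration, while the new tertiary centre may be a mixture because C6 becomes trigonal in the last step.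

**Step 8**
Reactants: 8 (1S,3S,5R)-5-bromo-3-chloro-2-ethenyl-2-hydroxy-4,4-dimethylcyclohexyl acetate
Product: 9 (1S,2Z,3R,5R)-5-bromo-2-(2-bromoethylidene)-3-chloro-4,4-dimethylcyclohexyl acetate
Conditions: PBr3 (0.45 equiv), pyridine (10 mol%), Et2O, −30 to 0 °C
Reagents that add atoms: phosphorus tribromide, BrP(Br)Br
Why: Allylic substitution with 1,3-transposition (SN2′, as in the linalool to geranyl bromide conversion), in which bromide attacks the terminal carbon of the bromophosphite of the tertiary vinyl carbinol, and allylic 1,3-strain makes the Z isomer (CH2Br syn to the carbon whose chlorine is axial, H syn to the equatorial acetate) strongly preferred both kinetically and on bromide-mediated equilibration.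

**Compound list**
1 | methyl 3,3-dimethylpent-4-enoate | COC(=O)CC(C)(C)C=C | starting material
2 | 3,3-dimethylpent-4-enal | O=CCC(C)(C)C=C | intermediate
3 | (2S)-2-chloro-3,3-dimethylpent-4-enal | O=C[C@@H](Cl)C(C)(C)C=C | intermediate
4 | (3S)-1,1-dibromo-3-chloro-4,4-dimethylhex-5-en-2-ol (both C2 epimers) | BrC(Br)C(O)[C@@H](Cl)C(C)(C)C=C | intermediate
5 | (3S)-1,1-dibromo-3-chloro-4,4-dimethylhex-5-en-2-one | BrC(Br)C(=O)[C@@H](Cl)C(C)(C)C=C | intermediate
6 | (2S,4R)-4,6-dibromo-2-chloro-3,3-dimethylcyclohexan-1-one (both C6 epimers) | BrC1C[C@@H](Br)C(C)(C)[C@H](Cl)C1=O | intermediate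
7 | (1S,3S,5R)-5-bromo-3-chloro-4,4-dimethyl-2-oxocyclohexyl acetate | CC(=O)O[C@H]1C[C@@H](Br)C(C)(C)[C@H](Cl)C1=O | intermediate
8 | (1S,3S,5R)-5-bromo-3-chloro-2-ethenyl-2-hydroxy-4,4-dimethylcyclohexyl acetate (both C2 epimers) | CC(=O)O[C@H]1C[C@@H](Br)C(C)(C)[C@H](Cl)C1(O)C=C | intermediate
9 | (1S,2Z,3R,5R)-5-bromo-2-(2-bromoethylidene)-3-chloro-4,4-dimethylcyclohexyl acetate | CC(=O)O[C@H]1C[C@@H](Br)C(C)(C)[C@H](Cl)/C1=C\CBr | target

**Totals**
Total step count: 8. Longest linear sequence: 8 steps (fully linear from 1).

**Steps most likely to fail, with fallbacks**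

Step 5 (key cyclisation). Risks are competing 5-exo closure, incomplete facial control of the bromine transfer at C3, and epimerisation of the α-chloro centre. Any C3 epimer carried forward would erode the enantiomeric purity once C5 can equilibrate.
Fallback, from 5 back to 7: one equivalent of KOAc (18-crown-6, MeCN, 0 °C) replaces one bromine of 5 to give (3S)-1-bromo-3-chloro-4,4-dimethyl-2-oxohex-5-en-1-yl acetate F1. F1 is then cyclised with Mn2(CO)10 (10 mol%) under blue light in CH2Cl2. The captodative α-acetoxy-α-keto radical from F1 is more stabilised and adds reversibly, so ring size and bromide orientation are reached under thermodynamic bias. The cyclised product is 7 itself after the KOAc/AcOH equilibration of C1.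

Step 7 (vinyl addition next to an acetate). Risks are attack on or 1,2-migration of the acetate and enolisation of the α-hetero-substituted ketone.
Fallback, from 6 back to 8: 6 is first equilibrated (trace HBr in AcOH) to the epimer with the α-bromine equatorial. CH2=CHMgBr/CeCl3 is then added at −78 °C; attack occurs anti to the axial chlorine. On warming to 0 °C the alkoxide displaces the neighbouring α-bromide to give the vinyl epoxide (1R,2S,4R,6R)-4-bromo-2-chloro-1-ethenyl-3,3-dimethyl-7-oxabicyclo[4.1.0]heptane F2. CsOAc/AcOH in DMF at 60 °C opens F2 at the secondary epoxide carbon with inversion. This puts the acetate on C1 with the required configuration and gives 8 as a single C2 epimer.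

Step 8 (allylic transposition). Risks are mixtures of SN2 and SN2′ products or alkene isomers, exchange of the allylic chloride at C5 for bromide, and participation by the neighbouring acetate.
Fallback, from 8 back to 9: pyridinium chlorochromate (C5H5NH[CrO3Cl]) in CH2Cl2 effects the oxidative 1,3-transposition (Babler–Dauben) of the tertiary vinyl carbinol to the enal (1S,2Z,3R,5R)-5-bromo-3-chloro-4,4-dimethyl-2-(2-oxoethylidene)cyclohexyl acetate F3. NaBH4/CeCl3·7H2O in MeOH at −40 °C reduces F3 to (1S,2Z,3R,5R)-5-bromo-3-chloro-2-(2-hydroxyethylidene)-4,4-dimethylcyclohexyl acetate F4. CBr4/PPh3 in CH2Cl2 at 0 °C (Appel) converts the primary allylic alcohol F4 into 9 without ionising conditions.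

**Further compounds**
F1 | step 5 | (3S)-1-bromo-3-chloro-4,4-dimethyl-2-oxohex-5-en-1-yl acetate (both C1 epimers) | CC(=O)OC(Br)C(=O)[C@@H](Cl)C(C)(C)C=C
F2 | step 7 | (1R,2S,4R,6R)-4-bromo-2-chloro-1-ethenyl-3,3-dimethyl-7-oxabicyclo[4.1.0]heptane | O1[C@@H]2C[C@@H](Br)C(C)(C)[C@H](Cl)[C@]12C=C
F3 | step 8 | (1S,2Z,3R,5R)-5-bromo-3-chloro-4,4-dimethyl-2-(2-oxoethylidene)cyclohexyl acetate | CC(=O)O[C@H]1C[C@@H](Br)C(C)(C)[C@H](Cl)/C1=C\C=O
F4 | step 8 | (1S,2Z,3R,5R)-5-bromo-3-chloro-2-(2-hydroxyethylidene)-4,4-dimethylcyclohexyl acetate | CC(=O)O[C@H]1C[C@@H](Br)C(C)(C)[C@H](Cl)/C1=C\CO
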